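The runs are simulated for substances that don't exist; noise was put on by code.

- On its small charge the alder run has made 21.3% of its starting material at 67 min, and at that time the oak run has made 29.9% and the cedar run 38.3%, so the alder share is less than the oak share and the oak share less than the cedar share.

| flask | starting material | product | time |
|---|---|---|---|
| oak | 80.0 mM |  |  |
| alder | 32.0 mM |  |  |
| birch | 80.0 mM | 24.0 mM |  |
| cedar | 160 mM |  |  |
| maple | 370 mM |  | 67 min |

| oak run: time / min | oak run: [product] / mM | alder run: time / min | alder run: [product] / mM | birch run: time / min | birch run: [product] / mM | cedar run: time / min | cedar run: [product] / mM |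
|---|---|---|---|---|---|---|---|
| 2.7 | 3.45 | 2.7 | 1.22 | 2.7 | 27.21 | 2.7 | 7.32 |
| 4.6 | 5.24 | 4.6 | 1.29 | 4.6 | 29.19 | 4.6 | 12.25 |
| 7.8 | 8.14 | 7.8 | 2.40 | 7.8 | 32.18 | 7.8 | 19.68 |
| 13 | 11.99 | 13 | 3.67 | 13 | 36.20 | 13 | 29.14 |
| 23 | 17.57 | 23 | 4.94 | 23 | 41.41 | 23 | 42.56 |
| 39 | 21.73 | 39 | 6.28 | 39 | 45.79 | 39 | 53.66 |
| 67 | 23.92 | 67 | 6.82 | 67 | 47.85 | 67 | 61.24 |

(standard deviation of a reading: 0.2 mM)

- Overall: starting material -> product.
- Constant volume, constant temperature.
- Readings of a species count what is bound in complexes too.
- An order is taken over about fifteen percent of the charge, up and down.

- apparent order in [starting material] of the starting rate, round the charge of the oak run (the rate where two percent of its starting material have turned into product) (one fixed amount of product, the same in the runs compared)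
- product in the maple run at 67 min, as a share of the starting material charged

- From oak to cedar I read 0.356 for the share exponent, the logarithm of the ratio of shares (yields) over the logarithm of the ratio of charges, at one time.
- Zero is the symmetric case: if every step is first order in [starting material], the share at one time does not depend on the charge.
- These runs stand off that zero. Doubling the charge from oak to cedar multiplies the product made by 7.8 min by 2.42, more than the 2.00 of first order, so I read an order of 1.27 over that span.
- Turn the question round: for the maple run to fall below the cedar share, the exponent must turn negative. Carrying my positive reading up to the maple charge, I commit to 51.6%.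
- The forecast gives an order of 1.25 and 29%, and says that the early plateaus in its view “points to the catalyst dying”. Its share lies below cedar's, an exponent of −0.331, so you see the two reckonings part on the sign.

    2 starting material ⇌ substrate dimer, settled at all times (10.80 L mol⁻¹)
    substrate dimer → product + starting material (0.05568 min⁻¹)
    starting material → decomposed substrate (0.04128 min⁻¹)
    starting material → product (0.004698 min⁻¹)

The flask gives an order of 1.3, and the maple run gives 48.1%, above the cedar share, so the exponent keeps its sign and reads 0.273 from cedar to maple. Carried down from oak, the oak-to-cedar exponent gives 21.6% for the alder run, against the 21.3% read there. What holds the maple run down is the reaction of starting material to decomposed substrate: the same run without it reaches 71.8%, 24 percentage points above its 48.1%.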